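Ring C of the flavonol is cut at C3–C4 and O1–C2. The C4 carbonyl is the formyl carbon of a ring A salicylaldehyde whose chelated phenol becomes O1. C3 with its oxygen and C2 with the anisyl ring are the two carbons of a polarised aryl siloxyalkyne. One rhodium-catalysed oxidative annulation should therefore close ring C, complete the kaempferide skeleton and leave the C3 oxygen as the only silyl ether. Fluoride then frees this hydroxyl alone for sulfation before the benzyl ethers are hydrogenolysed. The precursors are a 2,4-dibenzylated phloroglucinaldehyde and the triisopropylsilyl ynol ether made from methyl anisate.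

Key step: step 3

Assumption: the two sulfate monoesters are drawn as free acids, as the target is; they would be handled as sodium salts (amine-free, because pyridine retards benzyl ether hydrogenolysis), and the acid form of the target is released at the end by brief contact with a cold H+-form cation-exchange resin.

Step 1
Reactants: 1 2,4,6-trihydroxybenzaldehyde; 2 benzyl bromide
Product: 3 2,4-bis(benzyloxy)-6-hydroxybenzaldehyde
Conditions: BnBr (2.1 equiv), K2CO3 (2.2 equiv), DMF, 0 °C → rt
Reagents that add atoms: benzyl bromide (2), BrCc1ccccc1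
Why: Williamson etherification, in which the 4-hydroxyl and one ortho hydroxyl are alkylated while the remaining ortho hydroxyl, locked in a hydrogen bond to the formyl oxygen, is the least nucleophilic site and should stay free as the later directing group.

Step 2
Reactants: 4 methyl 4-methoxybenzoate; 5 triisopropylsilyl trifluoromethanesulfonate
Product: 8 1-methoxy-4-[(triisopropylsilyloxy)ethynyl]benzene, via lithium dibromoenolate 6 (not isolated), via lithium ynolate 7 (not isolated)
Conditions: CH2Br2, LiTMP (lithium 2,2,6,6-tetramethylpiperidide), THF, −78 °C; LiN(SiMe3)2, −78 → −20 °C; n-BuLi, −78 °C → rt; TIPSOTf (2.2 equiv), −78 → 0 °C; non-acidic work-up, filtration through NEt3-deactivated alumina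
Reagents that add atoms: dibromomethane, BrCBr; triisopropylsilyl trifluoromethanesulfonate (5), CC(C)[Si](OS(=O)(=O)C(F)(F)F)(C(C)C)C(C)C
Why: Kowalski ester homologation stopped at the ynolate, in which acylation of LiCHBr2 gives dibromoenolate 6, bromine–lithium exchange triggers a 1,2-shift of the electron-rich anisyl group to ynolate 7, and the hard, bulky silyl triflate silylates on oxygen to the isolable triisopropylsilyl ynol ether (the second equivalent of triflate is consumed by the methoxide set free).

Step 3
Reactants: 3 2,4-bis(benzyloxy)-6-hydroxybenzaldehyde; 8 1-methoxy-4-[(triisopropylsilyloxy)ethynyl]benzene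
Product: 9 5,7-bis(benzyloxy)-2-(4-methoxyphenyl)-3-(triisopropylsilyloxy)-4H-chromen-4-one
Conditions: [Cp*RhCl2]2 (2.5 mol%), anhydrous Cu(OAc)2 (2.2 equiv), Na2CO3 (2.5 equiv), 4 Å MS, PhMe, 80 °C, N2; 8 (1.5 equiv) added slowly; no silver salt
Reagents that add atoms: none
Why: Proposed new method: the phenoxide of 3 binds the Cp*Rh centre (trivalent rhodium) and steers acetate-assisted cleavage of the formyl C–H bond to a five-membered acyl rhodacycle, the siloxyalkyne inserts into the Rh–acyl bond (C3–C4) to give a seven-membered rhodacycle, and C–O reductive elimination (O1–C2) releases the chromone and monovalent rhodium, which Cu(OAc)2 reoxidises. The closest known reaction type is the rhodium-catalysed, copper-mediated oxidative annulation of salicylaldehydes with diaryl or aryl alkyl alkynes to 2,3-disubstituted chromones, to which oxygen-substituted alkynes have not been submitted. Ring C is closed as a formal [4+2] annulation in which the O1–C8a–C4a–C4 unit of the aldehyde takes up the two alkyne carbons, the last bond arising by C(sp2)–O reductive elimination with contraction of the seven-membered metallacycle to the six-membered pyranone. No stereocentre is formed. The step needs a single sense of insertion, acyl to the oxygen-bearing alkyne carbon and rhodium to the aryl-bearing one, and both the polarisation of the ynol ether (electrophilic at its O-substituted carbon) and the usual preference of the metal for the aryl-substituted carbon, seen when aryl alkyl alkynes place the aryl group at C2, point that way. Na2CO3, molecular sieves, slow addition of 8 and the absence of silver should keep acetic acid, water and the free phenol from adding across the acid-sensitive ynol ether, while benzyl ethers, the anisyl ether and the silyl group are inert to the oxidant.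

Step 4
Reactants: 9 5,7-bis(benzyloxy)-2-(4-methoxyphenyl)-3-(triisopropylsilyloxy)-4H-chromen-4-one
Product: 10 5,7-bis(benzyloxy)-3-hydroxy-2-(4-methoxyphenyl)-4H-chromen-4-one
Conditions: Bu4NF (1.1 equiv), AcOH (1.1 equiv), THF, 0 °C
Reagents that add atoms: none
Why: Fluoride-induced desilylation, in which the Si–O bond of the enol-type silyl ether is cleaved under acetic acid buffering, conditions to which the benzyl ethers, the methyl ether and the chromone are inert.

Step 5
Reactants: 10 5,7-bis(benzyloxy)-3-hydroxy-2-(4-methoxyphenyl)-4H-chromen-4-one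
Product: 11 5,7-bis(benzyloxy)-2-(4-methoxyphenyl)-4-oxo-4H-chromen-3-yl hydrogen sulfate
Conditions: SO3·pyridine (5 equiv), pyridine, 50 °C; then aq NaHCO3, isolation as the sodium salt
Reagents that add atoms: sulfur trioxide–pyridine complex, [O-]S(=O)(=O)[n+]1ccccc1
Why: O-sulfation with a sulfur trioxide–amine complex, in which the 3-hydroxyl is the only free hydroxyl so that no site selectivity is required, and the basic medium keeps the acid-labile monoester as its salt.

Step 6
Reactants: 11 5,7-bis(benzyloxy)-2-(4-methoxyphenyl)-4-oxo-4H-chromen-3-yl hydrogen sulfate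
Product: 12 kaempferide 3-O-sulfate
Conditions: H2 (1 atm), Pd/C (10 wt% palladium on carbon), MeOH–THF, rt; then H+-form resin, 0 °C
Reagents that add atoms: none
Why: Catalytic hydrogenolysis of the two aryl benzyl ethers under neutral conditions, which aryl sulfate salts, the aryl methyl ether and the chromone C2–C3 double bond are expected to survive.

Compound list
1 | 2,4,6-trihydroxybenzaldehyde | O=Cc1c(O)cc(O)cc1O | starting material
2 | benzyl bromide | BrCc1ccccc1 | starting material
3 | 2,4-bis(benzyloxy)-6-hydroxybenzaldehyde | O=Cc1c(O)cc(OCc2ccccc2)cc1OCc1ccccc1 | intermediate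
4 | methyl 4-methoxybenzoate | COC(=O)c1ccc(OC)cc1 | starting material
5 | triisopropylsilyl trifluoromethanesulfonate | CC(C)[Si](OS(=O)(=O)C(F)(F)F)(C(C)C)C(C)C | starting material
6 | lithium 2,2-dibromo-1-(4-methoxyphenyl)ethen-1-olate (lithium dibromoenolate) | COc1ccc(cc1)C([O-])=C(Br)Br.[Li+] | intermediate
7 | lithium 2-(4-methoxyphenyl)ethyn-1-olate (lithium ynolate) | COc1ccc(cc1)C#C[O-].[Li+] | intermediate
8 | 1-methoxy-4-[(triisopropylsilyloxy)ethynyl]benzene | COc1ccc(cc1)C#CO[Si](C(C)C)(C(C)C)C(C)C | intermediate
9 | 5,7-bis(benzyloxy)-2-(4-methoxyphenyl)-3-(triisopropylsilyloxy)-4H-chromen-4-one | COc1ccc(-c2oc3cc(OCc4ccccc4)cc(OCc4ccccc4)c3c(=O)c2O[Si](C(C)C)(C(C)C)C(C)C)cc1 | intermediate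
10 | 5,7-bis(benzyloxy)-3-hydroxy-2-(4-methoxyphenyl)-4H-chromen-4-one | COc1ccc(-c2oc3cc(OCc4ccccc4)cc(OCc4ccccc4)c3c(=O)c2O)cc1 | intermediate
11 | 5,7-bis(benzyloxy)-2-(4-methoxyphenyl)-4-oxo-4H-chromen-3-yl hydrogen sulfate | COc1ccc(-c2oc3cc(OCc4ccccc4)cc(OCc4ccccc4)c3c(=O)c2OS(=O)(=O)O)cc1 | intermediate
12 | kaempferide 3-O-sulfate | COc1ccc(-c2oc3cc(O)cc(O)c3c(=O)c2OS(=O)(=O)O)cc1 | target

Total step count: 6. Longest linear sequence: 5 steps (steps 1, 3, 4, 5, 6 from 1; equally steps 2, 3, 4, 5, 6 from 4).

Steps most likely to fail

Step 3 (new method). The ynol ether may be consumed before it inserts, by protonation, hydration or copper-mediated oxidation. Insertion may also occur with the reversed regiochemistry, or the acyl rhodium intermediate may decarbonylate. The fallback uses known chemistry, sets out from 3 and comes back at 10, bypassing 8 and 9. Commercial 4-ethynylanisole F1 is lithiated (n-BuLi, THF, −78 °C) to lithium (4-methoxyphenyl)acetylide F2, and 2.2 equivalents are added to 3 to give the racemic propargylic alcohol 1-[2,4-bis(benzyloxy)-6-hydroxyphenyl]-3-(4-methoxyphenyl)prop-2-yn-1-ol F3. This is oxidised without purification (MnO2, CH2Cl2, rt) to the ynone 1-[2,4-bis(benzyloxy)-6-hydroxyphenyl]-3-(4-methoxyphenyl)prop-2-yn-1-one F4. Amine-mediated 6-endo cyclisation (Et2NH, EtOH, reflux) should give the flavone 5,7-bis(benzyloxy)-2-(4-methoxyphenyl)-4H-chromen-4-one F5. Epoxidation of its C2–C3 double bond with dimethyldioxirane (acetone–CH2Cl2, 0 °C) gives the racemic 2,3-epoxide 5,7-bis(benzyloxy)-1a-(4-methoxyphenyl)-1a,7a-dihydro-7H-oxireno[2,3-b]chromen-7-one F6, which catalytic p-TsOH opens to the 3-hydroxyflavone 10.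

Step 2. The 1,2-aryl migration may be incomplete, silylation may occur on carbon to give a silyl ketene, or the ynol ether may hydrolyse during isolation. The fallback sets out from silyl triflate 5 and comes back at 8 through the same ynolate 7. 4-Ethynylanisole F1 is deprotonated to lithium (4-methoxyphenyl)acetylide F2 and oxidised with LiOO-t-Bu (from t-BuOOH and LiN(SiMe3)2, THF, −78 → 0 °C). This oxygen transfer delivers ynolate 7 without any rearrangement, and silylation with 5 gives 8. The fallback makes no compound beyond F1, F2 and those of the compound list.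

Step 5. Sulfation of the hindered, hydrogen-bonded 3-hydroxyl may be sluggish, and the sulfate group may be lost during isolation of the polar salt. The fallback sets out from 10 and comes back at 11. 2,2,2-Trichloroethyl chlorosulfate with NEt3 and DMAP in THF should give the neutral, chromatographable diester 5,7-bis(benzyloxy)-2-(4-methoxyphenyl)-4-oxo-4H-chromen-3-yl 2,2,2-trichloroethyl sulfate F7. Zn dust with HCO2NH4 in MeOH at rt then removes the trichloroethyl group by reductive fragmentation and returns monoester 11, which is exchanged to its sodium salt before step 6.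

Further compounds
F1 | step 3 | 4-ethynylanisole | COc1ccc(C#C)cc1
F2 | step 3 | lithium (4-methoxyphenyl)acetylide | COc1ccc(cc1)C#C[Li]
F3 | step 3 | 1-[2,4-bis(benzyloxy)-6-hydroxyphenyl]-3-(4-methoxyphenyl)prop-2-yn-1-ol (racemic) | COc1ccc(cc1)C#CC(O)c1c(O)cc(OCc2ccccc2)cc1OCc1ccccc1
F4 | step 3 | 1-[2,4-bis(benzyloxy)-6-hydroxyphenyl]-3-(4-methoxyphenyl)prop-2-yn-1-one | COc1ccc(cc1)C#CC(=O)c1c(O)cc(OCc2ccccc2)cc1OCc1ccccc1
F5 | step 3 | 5,7-bis(benzyloxy)-2-(4-methoxyphenyl)-4H-chromen-4-one | COc1ccc(-c2cc(=O)c3c(OCc4ccccc4)cc(OCc4ccccc4)cc3o2)cc1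
F6 | step 3 | 5,7-bis(benzyloxy)-1a-(4-methoxyphenyl)-1a,7a-dihydro-7H-oxireno[2,3-b]chromen-7-one (racemic) | COc1ccc(cc1)C12OC1C(=O)c1c(OCc3ccccc3)cc(OCc3ccccc3)cc1O2
F0 | step 2 | none | none
F7 | step 5 | 5,7-bis(benzyloxy)-2-(4-methoxyphenyl)-4-oxo-4H-chromen-3-yl 2,2,2-trichloroethyl sulfate | COc1ccc(-c2oc3cc(OCc4ccccc4)cc(OCc4ccccc4)c3c(=O)c2OS(=O)(=O)OCC(Cl)(Cl)Cl)cc1
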